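(Readings and results were generated by integration for substances that don't exist; the scatter is artificial.)

Q, the limiting reagent in the epsilon flask (120 mM against 180 mM of X), was my yardstick, so I counted G as a share of the Q charged.

| flask | Q | X | time |
|---|---|---|---|
| epsilon | 120 mM | 180 mM |  |
| gamma | 48.0 mM | 108 mM |  |
| delta | 360 mM | 180 mM |  |
| zeta | 120 mM | 540 mM |  |
| alpha | 40.0 mM | 90.0 mM | 27 min |

- epsilon run (time / min: [G] / mM): 1.1: 3.3; 2.4: 7.4; 5.4: 14.4; 12: 25.7; 27: 36.0
- gamma run (time / min: [G] / mM): 1.1: 1.1; 2.4: 1.5; 5.4: 3.6; 12: 6.6; 27: 12.1
- delta run (time / min: [G] / mM): 1.1: 10.0; 2.4: 19.4; 5.4: 36.8; 12: 55.0; 27: 59.3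
- zeta run (time / min: [G] / mM): 1.1: 9.7; 2.4: 20.5; 5.4: 38.5; 12: 61.2; 27: 73.9

(standard deviation of a reading: 0.4 mM)

- Overall: Q + X -> G.
- Constant volume, constant temperature.
- Bound and free are read together.
- "The second partner" is X.
- An order is taken over about fifteen percent of the charge, up and down.

- apparent order in [Q] of the starting rate, round the charge of the epsilon run (the rate where two percent of its Q have turned into G) (one fixed amount of G, the same in the runs compared)
- apparent order in [X] of the starting rate, round the charge of the epsilon run (the rate where two percent of its Q have turned into G)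
- G in the alpha run at 27 min, as a share of the Q charged

In the epsilon run the first reading was 3.3 mM of G at 1.1 min, so its charge went at a share of about 0.0250 min⁻¹. The delta flask holds 3.00 times that Q and its first reading stood 3.03 times as high. The zeta flask holds 3.00 times that X and its first reading stood 2.94 times as high. So I took both orders as near one, and the starting share per minute as following X.

But delta, with the X of epsilon, stood at 16.5 % of its charge at 27 min and epsilon at 30.0 %, so I trusted no formula for the late end. Alpha and gamma, however, hold X to Q in one ratio, 2.25 and 2.25. So I joined the two ends by a charge clock, the reduced time: that starting share per minute, scaled to the flask's X, times the minutes. For alpha at 27 min it reads 0.338. I assumed that at one ratio an equal clock means an equal share turned. Gamma, richer in X, reaches that clock at 22.5 min, and a straight line between its readings at 12 min and 27 min gave me 21.8 %.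

The forecast gave orders of 0.96 and 1 and 22 % for alpha, “scaling from gamma's 25%”.

The flask gave orders of 1.0 and 1.0, and alpha reached 22.2 %.

    Q + X ⇌ G + Z (0.1494 M⁻¹ min⁻¹, 1.398 M⁻¹ min⁻¹)
    G → Wa (0.01266 min⁻¹)
    X + Z ⇌ XZ, settled at all times (56.70 M⁻¹)

A fit with these steps forecasts 22.3 % for alpha. The clock of alpha thus stood at 0.338 when 22.2 % had turned. Delta, at X to Q of 0.500, had a clock of 0.675 at 27 min, twice that of alpha, yet had turned less than alpha, 16.5 % of its charge.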